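The 14-membered carbocycle (C1–C14) is cut at C7=C8, the E-trisubstituted alkene that bears the C19 formyl group; one oxidation level up, this is the enoate that an α-alkylated phosphonoacetate and an aldehyde deliver. A single intramolecular Horner–Wadsworth–Emmons reaction therefore closes the macrocycle, creates C7=C8 and fixes its E geometry without touching C1, C3 or C4. The cyclisation substrate is an open chain that already holds the cis-2,2-dimethyltetrahydrofuran (O, C15, C1, C2, C3), the silyl-protected C18 alcohol, the Z-C11=C12 alkene, an aldehyde at C7 and a diethyl phosphonoacetate unit at C8. Chiral-pool limonene oxide supplies C1, an Evans aldol sets C3 and C4.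

Key step: step 17

Remark: atoms carry the macrocycle numbering (ring C1–C14; C15 ether carbon on C1; C18 the CH2O carbon on C4; C19 on C8; C20 the methyl on C12), the target is (1R,3R,4R,7E,11Z), and commercial (+)-limonene 1,2-oxide (cis/trans mixture, derived from (R)-limonene) is assumed as chiral-pool material because both epoxide isomers converge on one keto aldehyde.

Step 1
Reactants: 1 δ-valerolactone
Product: 3 5-[(4-methoxybenzyl)oxy]pentanoic acid, via potassium 5-hydroxypentanoate 2 (not isolated)
Conditions: KOH, 4-methoxybenzyl chloride, toluene, reflux; then aq. HCl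
Reagents that add atoms: potassium hydroxide, [K+].[OH-]; 4-methoxybenzyl chloride, COc1ccc(CCl)cc1
Why: Saponification of the lactone followed by Williamson etherification of the resulting alkoxide (any benzylic ester formed is hydrolysed in situ) should give the ether acid after acidification.

Step 2
Reactants: 3 5-[(4-methoxybenzyl)oxy]pentanoic acid; 4 (S)-4-benzyloxazolidin-2-one
Product: 6 (S)-4-benzyl-3-{5-[(4-methoxybenzyl)oxy]pentanoyl}oxazolidin-2-one, via mixed pivalic anhydride 5 (not isolated)
Conditions: t-BuCOCl, Et3N, THF, −20 °C; then 4, LiCl, −20 °C → rt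
Reagents that add atoms: none
Why: LiCl-assisted N-acylation of the oxazolidinone by a mixed anhydride is the standard entry to Evans imides and involves no stereocentre of the acyl chain.

Step 3
Reactants: 7 (4R)-limonene 1,2-oxide
Product: 9 (R)-6-oxo-3-(prop-1-en-2-yl)heptanal, via limonene-1,2-diol 8 (not isolated)
Conditions: H5IO6, THF/H2O, 0 °C → rt
Reagents that add atoms: water, O
Why: Acidic hydration of the epoxide and periodate glycol cleavage (Malaprade reaction) open the ring between the former epoxide carbons, leaving the isopropenyl group and the chiral-pool centre (future C1) untouched.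

Step 4
Reactants: 6 (S)-4-benzyl-3-{5-[(4-methoxybenzyl)oxy]pentanoyl}oxazolidin-2-one; 9 (R)-6-oxo-3-(prop-1-en-2-yl)heptanal
Product: 11 syn-aldol adduct (S)-4-benzyl-3-[(2S,3R,5R)-3-hydroxy-2-{3-[(4-methoxybenzyl)oxy]propyl}-8-oxo-5-(prop-1-en-2-yl)nonanoyl]oxazolidin-2-one, via Z-dibutylboron enolate 10 (not isolated)
Conditions: 6 (1.3 equiv), Bu2BOTf (1.2 equiv), Et3N (1.4 equiv), CH2Cl2, −78 → 0 °C; then 9, −78 → 0 °C; aq. NaH2PO4/Na2HPO4 (pH 7), MeOH, H2O2, 0 °C
Reagents that add atoms: none
Why: Evans syn aldol reaction, in which the Z-boron enolate attacks only the aldehyde (the methyl ketone is far less electrophilic and no free Bu2BOTf is left to enolise it) through a Zimmerman–Traxler chair whose enolate face is fixed by the (S)-benzyl auxiliary, setting C4 and C3 with the required syn relationship.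

Step 5
Reactants: 11 syn-aldol adduct
Product: 12 tetrahydrofuran ketone (S)-4-benzyl-3-{(2S)-2-[(2R,4R)-5,5-dimethyl-4-(3-oxobutyl)tetrahydrofuran-2-yl]-5-[(4-methoxybenzyl)oxy]pentanoyl}oxazolidin-2-one
Conditions: TsOH·H2O (10 mol%), CH2Cl2, 0 °C → rt
Reagents that add atoms: none
Why: Brønsted-acid-catalysed Markovnikov hydroalkoxylation, in which protonation of the 1,1-disubstituted alkene develops tertiary cation character at C15 that the C3 hydroxyl captures in a 5-exo closure, so no stereocentre is created and the cis C1/C3 relationship follows from the two existing centres.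

Step 6
Reactants: 12 tetrahydrofuran ketone
Product: 13 C13 acetate (S)-4-benzyl-3-{(2S)-2-[(2R,4R)-4-(2-acetoxyethyl)-5,5-dimethyltetrahydrofuran-2-yl]-5-[(4-methoxybenzyl)oxy]pentanoyl}oxazolidin-2-one
Conditions: mCPBA, CH2Cl2, rt → 40 °C
Reagents that add atoms: 3-chloroperbenzoic acid, OOC(=O)c1cccc(Cl)c1
Why: Baeyer–Villiger oxidation of the methyl ketone proceeds with migration of the primary alkyl group in preference to methyl, turning the two surplus carbons into an acetyl group on the C13 oxygen now that no alkene remains to be epoxidised.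

Step 7
Reactants: 13 C13 acetate
Product: 14 C18 alcohol 2-{(3R,5R)-5-[(2R)-1-hydroxy-5-[(4-methoxybenzyl)oxy]pentan-2-yl]-2,2-dimethyltetrahydrofuran-3-yl}ethyl acetate
Conditions: NaBH4, THF/H2O (4:1), 0 °C → rt
Reagents that add atoms: none
Why: Reductive removal of the oxazolidinone with NaBH4 in wet THF reduces the activated imide carbonyl to the C18 alcohol while an unactivated primary acetate is not reduced by this reagent, and the auxiliary is released for recovery.

Step 8
Reactants: 14 C18 alcohol
Product: 15 C18 silyl ether 2-{(3R,5R)-5-[(2R)-1-[(tert-butyldimethylsilyl)oxy]-5-[(4-methoxybenzyl)oxy]pentan-2-yl]-2,2-dimethyltetrahydrofuran-3-yl}ethyl acetate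
Conditions: TBSCl, imidazole, CH2Cl2, 0 °C → rt
Reagents that add atoms: tert-butyldimethylsilyl chloride, CC(C)(C)[Si](C)(C)Cl
Why: Imidazole-mediated silylation of a primary alcohol is routine and installs the protecting group that survives to the end game.

Step 9
Reactants: 15 C18 silyl ether
Product: 16 C13 alcohol 2-{(3R,5R)-5-[(2R)-1-[(tert-butyldimethylsilyl)oxy]-5-[(4-methoxybenzyl)oxy]pentan-2-yl]-2,2-dimethyltetrahydrofuran-3-yl}ethanol
Conditions: K2CO3 (cat.), MeOH, 0 °C → rt
Reagents that add atoms: none
Why: Base-catalysed transesterification (methanolysis) removes the acetate and leaves the silyl and 4-methoxybenzyl ethers intact.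

Step 10
Reactants: 16 C13 alcohol
Product: 17 C13 iodide tert-butyl{[(2R)-2-[(2R,4S)-4-(2-iodoethyl)-5,5-dimethyltetrahydrofuran-2-yl]-5-[(4-methoxybenzyl)oxy]pentyl]oxy}dimethylsilane (spatial arrangement unchanged; the ring descriptor changes only through CIP priority)
Conditions: I2, PPh3, imidazole, CH2Cl2, 0 °C → rt
Reagents that add atoms: iodine, [I][I]
Why: Appel-type iodination under Garegg–Samuelsson conditions converts the unhindered primary alcohol into the iodide by SN2 displacement of the alkoxyphosphonium ion.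

Step 11
Reactants: 18 ethyltriphenylphosphonium iodide; 19 3-[(tert-butyldimethylsilyl)oxy]propanal
Product: 23 (Z)-tert-butyl[(4-iodopent-3-en-1-yl)oxy]dimethylsilane, via ethylidenetriphenylphosphorane 20 (not isolated), via (1-iodoethyl)triphenylphosphonium iodide 21 (not isolated), via (1-iodoethylidene)triphenylphosphorane 22 (not isolated)
Conditions: 18, n-BuLi, THF, 0 °C; I2, −78 °C; NaHMDS, −78 → −20 °C; then 19, −78 °C → rt
Reagents that add atoms: iodine, [I][I]
Why: Stork–Zhao-type Wittig olefination, in which the α-iodo ylide reacts with the aldehyde under kinetic control through the cis-oxaphosphetane and should give the 2-iodoalkene with iodine cis to the chain (Z), the geometry later carried into C11=C12.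

Step 12
Reactants: 23 (Z)-tert-butyl[(4-iodopent-3-en-1-yl)oxy]dimethylsilane
Product: 24 (Z)-5-bromo-2-iodopent-2-ene
Conditions: Ph3PBr2, CH2Cl2, 0 °C → rt
Reagents that add atoms: triphenylphosphine dibromide, Br[P+](c1ccccc1)(c1ccccc1)c1ccccc1.[Br-]
Why: Triphenylphosphine dibromide converts primary silyl ethers directly into bromides (silyl transfer to bromide, then SN2 on the alkoxyphosphonium ion), and the vinyl iodide does not react.

Step 13
Reactants: 17 C13 iodide; 24 (Z)-5-bromo-2-iodopent-2-ene
Product: 26 tert-butyl{[(2R)-2-{(2R,4R)-4-[(Z)-6-bromo-3-methylhex-3-en-1-yl]-5,5-dimethyltetrahydrofuran-2-yl}-5-[(4-methoxybenzyl)oxy]pentyl]oxy}dimethylsilane, via alkylzinc iodide 25 (not isolated)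
Conditions: 17, Zn dust (BrCH2CH2Br/TMSCl-activated), THF, 40 °C; then 24, Pd(dppf)Cl2 (5 mol%), THF, rt
Reagents that add atoms: none
Why: Negishi sp3–sp2 cross-coupling, in which zinc inserts into the primary carbon–iodine bond and the palladium catalyst joins C13 to C12 with retention of the vinyl iodide geometry, the dppf ligand suppressing β-hydride elimination and the alkyl bromide being inert to both zinc reagent and catalyst.

Step 14
Reactants: 26 coupled bromide; 27 triethyl phosphonoacetate
Product: 29 ethyl (Z)-8-{(3R,5R)-5-[(2R)-1-[(tert-butyldimethylsilyl)oxy]-5-[(4-methoxybenzyl)oxy]pentan-2-yl]-2,2-dimethyltetrahydrofuran-3-yl}-2-(diethoxyphosphoryl)-6-methyloct-5-enoate (both C8 epimers), via sodium phosphonoacetate salt 28 (not isolated)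
Conditions: 27 (4 equiv), NaH (3.8 equiv), DMF, 0 °C → rt; then 26, 50 °C
Reagents that add atoms: none
Why: SN2 C-alkylation of the stabilised phosphonoacetate carbanion by the primary bromide forms C8–C9, the excess of the weakly basic nucleophile limiting dialkylation and elimination.

Step 15
Reactants: 29 phosphonate with C7 4-methoxybenzyl ether
Product: 30 ethyl (Z)-8-{(3R,5R)-5-[(2R)-1-[(tert-butyldimethylsilyl)oxy]-5-hydroxypentan-2-yl]-2,2-dimethyltetrahydrofuran-3-yl}-2-(diethoxyphosphoryl)-6-methyloct-5-enoate
Conditions: DDQ, CH2Cl2/aq. NaH2PO4/Na2HPO4 (pH 7), 0 °C → rt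
Reagents that add atoms: none
Why: Oxidative cleavage of the 4-methoxybenzyl ether by DDQ (benzylic hydride abstraction, hydrolysis of the oxocarbenium ion) is orthogonal to the silyl ether, the trisubstituted alkene and the phosphonoacetate.

Step 16
Reactants: 30 C7 alcohol
Product: 31 ethyl (Z)-8-{(3R,5R)-5-[(2R)-1-[(tert-butyldimethylsilyl)oxy]-5-oxopentan-2-yl]-2,2-dimethyltetrahydrofuran-3-yl}-2-(diethoxyphosphoryl)-6-methyloct-5-enoate
Conditions: Dess–Martin periodinane, CH2Cl2, 0 °C → rt
Reagents that add atoms: none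
Why: Dess–Martin oxidation stops at the aldehyde under near-neutral conditions that neither deprotonate the phosphonoacetate nor touch the silyl ether.

Step 17
Reactants: 31 C7 aldehyde / C8 phosphonoacetate
Product: 32 macrocyclic ethyl (7E,11Z)-enoate (1R,3R,4R; ring C1–C14 bridged by the C3–O–C15 ether, CO2Et on C8, CH2OTBS on C4)
Conditions: LiCl (20 equiv), DBU (10 equiv), MeCN, rt → 40 °C; 31 added by syringe pump over 12 h to 1 mM final concentration
Reagents that add atoms: none
Why: Intramolecular Horner–Wadsworth–Emmons olefination of the Masamune–Roush type: coordination of Li+ to the P=O and C=O oxygens acidifies the C8–H bond enough for DBU, the resulting carbanion attacks the C7 formyl group in a reversible step, and the four-membered P–O intermediate fragments to the enoate and diethyl phosphate. The closest known reaction type is the lithium-salt/amine HWE macrocyclisation of ω-formyl phosphonoacetates to macrocyclic trisubstituted enoates. The ring of 14 carbons closes end-to-end onto a sterically open formyl group, and the cis-disubstituted tetrahydrofuran and the Z alkene at C11=C12 build turns into the chain that bring the termini together. No stereocentre is formed; the only new stereo-element is the alkene geometry, and E (ester trans to C6) should result because the adducts of a stabilised phosphonate equilibrate before elimination. The step needs ring closure to beat oligomerisation, which the low stationary concentration secures, and because the carbons flanking the new alkene (C6, C9) are methylenes, no stereocentre is exposed to the base.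

Step 18
Reactants: 32 macrocyclic ethyl enoate
Product: 33 C19 allylic alcohol (C8 CH2OH, C18 silyl ether)
Conditions: i-Bu2AlH (3 equiv), CH2Cl2, −78 °C; aq. potassium sodium tartrate
Reagents that add atoms: none
Why: 1,2-Reduction of the conjugated ester by i-Bu2AlH gives the allylic alcohol without affecting either alkene, the cyclic ether or the silyl ether.

Step 19
Reactants: 33 C19 allylic alcohol
Product: 34 C18,C19 diol
Conditions: TBAF, THF, 0 °C → rt
Reagents that add atoms: none
Why: Fluoride-induced desilylation frees the primary C18 alcohol at a stage where no base-sensitive carbonyl group is present.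

Step 20
Reactants: 34 C18,C19 diol
Product: 35 hydroxy enal (C19 formyl, free C18 alcohol)
Conditions: MnO2 (activated), CH2Cl2, rt
Reagents that add atoms: none
Why: Activated MnO2 oxidises only the allylic alcohol, so the C19 enal forms while the saturated C18 alcohol and both alkene geometries remain unchanged.

Step 21
Reactants: 35 hydroxy enal; 36 Meldrum's acid
Product: 37 target, 3-oxo-3-{[(1R,3R,4R,7E,11Z)-8-formyl-12,15,15-trimethyl macrocyclic ether-4-yl]methoxy}propanoic acid (CNP0170412.1)
Conditions: 36 (1.2 equiv), toluene, 90 °C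
Reagents that add atoms: none
Why: Alcoholysis of Meldrum's acid, in which the C18 alcohol opens the dioxanedione and the resulting hemiketal ester expels acetone, should give the malonic half ester directly without base or coupling reagent.

Compound list
1 | δ-valerolactone | O=C1CCCCO1 | starting material
2 | potassium 5-hydroxypentanoate | [K+].[O-]C(=O)CCCCO | intermediate
3 | 5-[(4-methoxybenzyl)oxy]pentanoic acid | COc1ccc(COCCCCC(=O)O)cc1 | intermediate
4 | (S)-4-benzyloxazolidin-2-one | O=C1N[C@@H](Cc2ccccc2)CO1 | starting material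
5 | 5-[(4-methoxybenzyl)oxy]pentanoic pivalic anhydride | COc1ccc(COCCCCC(=O)OC(=O)C(C)(C)C)cc1 | intermediate
6 | (S)-4-benzyl-3-{5-[(4-methoxybenzyl)oxy]pentanoyl}oxazolidin-2-one | COc1ccc(COCCCCC(=O)N2[C@@H](Cc3ccccc3)COC2=O)cc1 | intermediate
7 | (4R)-limonene 1,2-oxide (cis/trans mixture at the epoxide) | CC(=C)[C@@H]1CCC2(C)OC2C1 | starting material
8 | (4R)-limonene-1,2-diol | CC(=C)[C@@H]1CCC(C)(O)C(O)C1 | intermediate
9 | (R)-6-oxo-3-(prop-1-en-2-yl)heptanal | O=CC[C@@H](CCC(C)=O)C(C)=C | intermediate
10 | Z-dibutylboron enolate of 6 | COc1ccc(COCCC/C=C(\OB(CCCC)CCCC)N2[C@@H](Cc3ccccc3)COC2=O)cc1 | intermediate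
11 | syn-aldol adduct, (2S,3R,5R)-3-hydroxy-8-oxo-5-isopropenylnonanoyl imide | COc1ccc(COCCC[C@H](C(=O)N2[C@@H](Cc3ccccc3)COC2=O)[C@H](O)C[C@@H](CCC(C)=O)C(C)=C)cc1 | intermediate
12 | tetrahydrofuran ketone imide (cis-2,4-disubstituted 5,5-dimethyltetrahydrofuran) | COc1ccc(COCCC[C@H](C(=O)N2[C@@H](Cc3ccccc3)COC2=O)[C@H]4C[C@@H](CCC(C)=O)C(C)(C)O4)cc1 | intermediate
13 | C13 acetate imide | COc1ccc(COCCC[C@H](C(=O)N2[C@@H](Cc3ccccc3)COC2=O)[C@H]4C[C@@H](CCOC(C)=O)C(C)(C)O4)cc1 | intermediate
14 | C18 alcohol, C13 acetate | COc1ccc(COCCC[C@H](CO)[C@H]2C[C@@H](CCOC(C)=O)C(C)(C)O2)cc1 | intermediate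
15 | C18 tert-butyldimethylsilyl ether, C13 acetate | COc1ccc(COCCC[C@H](CO[Si](C)(C)C(C)(C)C)[C@H]2C[C@@H](CCOC(C)=O)C(C)(C)O2)cc1 | intermediate
16 | C13 alcohol | COc1ccc(COCCC[C@H](CO[Si](C)(C)C(C)(C)C)[C@H]2C[C@@H](CCO)C(C)(C)O2)cc1 | intermediate
17 | C13 iodide | COc1ccc(COCCC[C@H](CO[Si](C)(C)C(C)(C)C)[C@H]2C[C@@H](CCI)C(C)(C)O2)cc1 | intermediate
18 | ethyltriphenylphosphonium iodide | CC[P+](c1ccccc1)(c1ccccc1)c1ccccc1.[I-] | starting material
19 | 3-[(tert-butyldimethylsilyl)oxy]propanal | O=CCCO[Si](C)(C)C(C)(C)C | starting material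
20 | ethylidenetriphenylphosphorane | CC=P(c1ccccc1)(c1ccccc1)c1ccccc1 | intermediate
21 | (1-iodoethyl)triphenylphosphonium iodide | CC(I)[P+](c1ccccc1)(c1ccccc1)c1ccccc1.[I-] | intermediate
22 | (1-iodoethylidene)triphenylphosphorane | CC(I)=P(c1ccccc1)(c1ccccc1)c1ccccc1 | intermediate
23 | (Z)-tert-butyl[(4-iodopent-3-en-1-yl)oxy]dimethylsilane | C/C(I)=C/CCO[Si](C)(C)C(C)(C)C | intermediate
24 | (Z)-5-bromo-2-iodopent-2-ene | C/C(I)=C/CCBr | intermediate
25 | C13 alkylzinc iodide | COc1ccc(COCCC[C@H](CO[Si](C)(C)C(C)(C)C)[C@H]2C[C@@H](CC[Zn]I)C(C)(C)O2)cc1 | intermediate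
26 | coupled (Z)-alkenyl C9 bromide | COc1ccc(COCCC[C@H](CO[Si](C)(C)C(C)(C)C)[C@H]2C[C@@H](CC/C(C)=C\CCBr)C(C)(C)O2)cc1 | intermediate
27 | triethyl phosphonoacetate | CCOC(=O)CP(=O)(OCC)OCC | starting material
28 | sodium salt of triethyl phosphonoacetate | CCOC(=O)[CH-]P(=O)(OCC)OCC.[Na+] | intermediate
29 | C8 phosphonoacetate with C7 4-methoxybenzyl ether | COc1ccc(COCCC[C@H](CO[Si](C)(C)C(C)(C)C)[C@H]2C[C@@H](CC/C(C)=C\CCC(P(=O)(OCC)OCC)C(=O)OCC)C(C)(C)O2)cc1 | intermediate
30 | C8 phosphonoacetate with C7 alcohol | OCCC[C@H](CO[Si](C)(C)C(C)(C)C)[C@H]1C[C@@H](CC/C(C)=C\CCC(P(=O)(OCC)OCC)C(=O)OCC)C(C)(C)O1 | intermediate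
31 | acyclic C7 aldehyde with C8 phosphonoacetate | O=CCC[C@H](CO[Si](C)(C)C(C)(C)C)[C@H]1C[C@@H](CC/C(C)=C\CCC(P(=O)(OCC)OCC)C(=O)OCC)C(C)(C)O1 | intermediate
32 | macrocyclic ethyl (7E,11Z)-enoate, C18 silyl ether | C/C1=C/CC/C(C(=O)OCC)=C\CC[C@H](CO[Si](C)(C)C(C)(C)C)[C@H]2C[C@@H](CC1)C(C)(C)O2 | intermediate
33 | macrocyclic C19 allylic alcohol, C18 silyl ether | C/C1=C/CC/C(CO)=C\CC[C@H](CO[Si](C)(C)C(C)(C)C)[C@H]2C[C@@H](CC1)C(C)(C)O2 | intermediate
34 | macrocyclic C18,C19 diol | C/C1=C/CC/C(CO)=C\CC[C@H](CO)[C@H]2C[C@@H](CC1)C(C)(C)O2 | intermediate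
35 | macrocyclic hydroxy enal | C/C1=C/CC/C(C=O)=C\CC[C@H](CO)[C@H]2C[C@@H](CC1)C(C)(C)O2 | intermediate
36 | Meldrum's acid (2,2-dimethyl-1,3-dioxane-4,6-dione) | CC1(C)OC(=O)CC(=O)O1 | starting material
37 | CNP0170412.1, C18 hydrogen malonate of the (1R,3R,4R,7E,11Z)-enal | C/C1=C/CC/C(C=O)=C\CC[C@H](COC(=O)CC(=O)O)[C@H]2C[C@@H](CC1)C(C)(C)O2 | target

Total step count: 21. Longest linear sequence: 18 steps (steps 1, 2, 4–10 and 13–21, from δ-valerolactone; 17 from limonene oxide).

Steps most likely to fail

Step 17. Ring closure may lose to intermolecular olefination (cyclic dimers and oligomers), or the E preference may erode if elimination outruns equilibration in a strained transition state. The fallback makes C7=C8 between two molecules and closes the ring at C12–C13 instead; it sets out from iodide 17 (with bromide 24 and phosphonoacetate 27) and rejoins the route at macrocycle 32. Alkylation of the sodium salt 28 with 24 should give ethyl (Z)-2-(diethoxyphosphoryl)-6-iodohept-5-enoate F1. DDQ cleavage of the 4-methoxybenzyl ether of 17 should give the iodo alcohol F2, and Dess–Martin oxidation the iodo aldehyde F3. An intermolecular HWE reaction of F3 with F1 (LiCl, i-Pr2NEt, MeCN) should give the acyclic (E)-enoate diiodide F4. Zinc dust should insert selectively into the alkyl carbon–iodine bond to give the alkylzinc iodide F5, and slow addition of F5 to Pd(dppf)Cl2 in THF should close the macrocycle by intramolecular Negishi coupling with retention of the Z geometry, giving 32.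

Step 21. Knoevenagel condensation of the active methylene (of Meldrum's acid or of the product) with the C19 enal may compete with alcoholysis at 90 °C. The fallback is a two-stage malonylation at or below room temperature; it sets out from 35 and 36 and returns at 37. Heating 36 with allyl alcohol gives allyl hydrogen malonate F6; esterification of 35 with F6 (EDC·HCl, DMAP cat., CH2Cl2, 0 °C) should give the allyl malonate F7; Pd(PPh3)4 with sodium 4-methylbenzenesulfinate in THF/MeOH then transfers the allyl group to the sulfinate under neutral conditions and releases 37 after mild acidification.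

Step 5. Proton loss from the C15 cation (alkene migration toward C1, which on re-protonation could erode the C1 configuration) or acid-promoted carbonyl–ene closure of the ketone onto the isopropenyl group may compete with ether formation. The fallback replaces protic activation by halocyclisation and radical reduction; it sets out from 11 and returns at 12. N-Iodosuccinimide in MeCN at 0 °C should give the 5-exo iodoether F8 (CH2I on C15, epimers at C15 of no consequence), and Bu3SnH with AIBN in toluene at 80 °C should remove the iodine to give 12.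

Further compounds
F1 | step 17 | ethyl (Z)-2-(diethoxyphosphoryl)-6-iodohept-5-enoate | C/C(I)=C/CCC(P(=O)(OCC)OCC)C(=O)OCC
F2 | step 17 | C13 iodide with free C7 alcohol | OCCC[C@H](CO[Si](C)(C)C(C)(C)C)[C@H]1C[C@@H](CCI)C(C)(C)O1
F3 | step 17 | C13 iodide with C7 aldehyde | O=CCC[C@H](CO[Si](C)(C)C(C)(C)C)[C@H]1C[C@@H](CCI)C(C)(C)O1
F4 | step 17 | acyclic (E)-enoate with C13 alkyl iodide and C12 vinyl iodide | C/C(I)=C/CC/C(C(=O)OCC)=C\CC[C@H](CO[Si](C)(C)C(C)(C)C)[C@H]1C[C@@H](CCI)C(C)(C)O1
F5 | step 17 | C13 alkylzinc iodide of F4 | C/C(I)=C/CC/C(C(=O)OCC)=C\CC[C@H](CO[Si](C)(C)C(C)(C)C)[C@H]1C[C@@H](CC[Zn]I)C(C)(C)O1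
F6 | step 21 | allyl hydrogen malonate | OC(=O)CC(=O)OCC=C
F7 | step 21 | C18 allyl malonate of hydroxy enal 35 | C/C1=C/CC/C(C=O)=C\CC[C@H](COC(=O)CC(=O)OCC=C)[C@H]2C[C@@H](CC1)C(C)(C)O2
F8 | step 5 | iodoether, 2-(iodomethyl)-2-methyltetrahydrofuran analogue of 12 | COc1ccc(COCCC[C@H](C(=O)N2[C@@H](Cc3ccccc3)COC2=O)[C@H]4C[C@@H](CCC(C)=O)C(C)(CI)O4)cc1
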